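Numbering and abbreviations: C1 is the carboxyl carbon and C2 its methyl-bearing neighbour. O1–O2 is the peroxide (O1 on C6, O2 on C3) and C3–C6 are the dioxane carbons. C7–C9 form the tether, C10–C12 and C19 belong to ring B, and C13–C18 to ring A (C18 = CMe2). TBS = tert-butyldimethylsilyl, TBDPS = tert-butyldiphenylsilyl, Ms = methanesulfonyl, Tf = trifluoromethanesulfonyl. CIP descriptors change along the route where substituent priorities change; the spatial arrangement changes only where a step says so.

## Structural features

The target is a 1,2-dioxane (O1–O2, C3–C6) that carries the α-methyl carboxylic acid unit C1–C2 at C3 and, at the quaternary C6, a methyl group and the three-carbon tether C7–C9. The tether ends in the exocyclic trisubstituted alkene C9=C10 on ring B of an octahydronaphthalene. Its ring fusion is the tetrasubstituted alkene C13=C14, and ring A carries the gem-dimethyl carbon C18 directly next to C13. C2 and C3 are contiguous stereocentres (2S,3S, methyl and ring oxygen anti in the extended chain), and C6 (S) stands 1,4 to C3 with the C3 side chain cis to the C7 arm. The carbobicycle has no stereocentre, but the geometry of C9=C10 (C8 on the side of C19, Z) is a stereo-element that a late olefination of a ring-B ketone could not control. The O–O bond is fragile towards low-valent metals, boranes, hydrides, strong bases and radicals, and C3–H can be lost in a Kornblum–DeLaMare fragmentation. Once C1 is a carbonyl, C2 can epimerise and the C3–O bond lies β to it; the exocyclic alkene can migrate under acid. The real difficulty is to build the carbocycle with organometallic chemistry while fixing the C9=C10 geometry and the ring-fusion alkene, and still to deliver an intact, configurationally defined peroxide. The key step exploits the blocked C18 position: the ring-A ketone at C13 can enolise only towards C14, so one enol triflate forms and a coupling of C12 with C13 puts the alkene exactly at the ring fusion.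

## Logic of the disconnections

**37 to 34 (through 36 and 35).** No skeletal bond is cut. The C1 carboxyl is taken back to the primary alcohol 35 and its silyl ether 34. The reason is that a C1 carbonyl would make C2–H acidic and place the C3–O bond β to a carbonyl during the carbanion chemistry of the fragment union. The gain is a robust, non-epimerisable C2 centre. The demand is an oxidation in step 24 that spares two alkenes and the O–O bond.

**34 to 16 and 31 (through 33).** The C7–C8 bond is cut, in the forward sense as the C7=C8 alkene of 33 followed by saturation. C7 is neopentylic and β to the peroxide, so it can only arrive as a carbonyl carbon. The gain is full convergence: the peroxide half 31 and the carbocyclic half 16 are made separately. The demands are a carbanion addition to 31 that is faster than attack on the O–O bond, and a reduction of 33 that touches only C7=C8.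

**16 to 12 (through 14 and 13).** The C8–P bond is cut back to the C8–O bond. The reason is that a silyl ether is inert to borane and palladium, whereas a phosphorus or halogen substituent at the allylic position is not. The demand is substitution at C8 without allylic transposition, so that the C9=C10 geometry of 12 is carried into 16.

**12 to 10 (through 11), the key disconnection.** The C12–C13 bond is cut, which opens ring B. Cutting here removes the only ring whose alkene position is hard to control and leaves a monocyclic enol triflate with a vinyl group as the latent C12 nucleophile. The demands are hydroboration of the vinyl group alone, with boron on C12, and a coupling that does not disturb the C9=C10 geometry.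

**10 to 6 (through 9, 8 and 7).** The O–S bond of the triflate and the C11=C12 bond are cut. The vinyl group is traced to the ester carbon of 6 and the triflate to the ketone. The gain is a keto ester that a three-component union can deliver. The demands are a methylenation in step 5 that discriminates an enal from a hindered ketone, and an enolisation in step 6 that has only one α-hydrogen to choose.

**6 to 2, 3 and 4 (through 5).** The C10–C19 bond (conjugate addition) and the C9=C10 bond (Wittig) are cut. This is where the alkene geometry is set: an α-substituted stabilised ylide places C8 trans to the ester carbon C11. The gain is three simple components. The demand is that the conjugate addition is complete before 4 is added.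

**2 to 1.** The C14=C19 bond is cut. The demand is α-methylenation at the only enolisable position.

**31 to 30.** The bond between C7 and the extra carbon C8′ of a 1,2-diol is restored. A glycol is a stable carrier for the sensitive α-peroxy aldehyde and is released by a reagent that ignores peroxides.

**30 to 29.** The C3–O2 bond is cut. The dioxane is opened to a tertiary hydroperoxide at C6 and a secondary mesylate at C3. The demand is an intramolecular SN2 reaction with clean inversion at C3 that is faster than elimination or fragmentation.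

**29 to 27 (through 28).** The C6–O1 bond is cut back to a C6–C7 epoxide, and the epoxide to an allylic alcohol. The reason is that a tertiary C–OOH bond can be made stereospecifically by acid-catalysed opening of a trisubstituted epoxide, and the epoxide by reagent-controlled epoxidation. The demands are inversion at C6 in step 18, and mesylation of C3 before the epoxide exists, so that no hydroxyl can open it.

**27 to 23 (through 26, 25 and 24).** Only protecting-group and oxidation-state bonds are cut (acetate, mesylate, silyl ether, auxiliary). The demand is that the imide is reduced in the presence of the acetate.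

**23 to 19 and 20 (through 21 and 22).** The C2–C3 bond is cut (aldol). This sets C2 with its final arrangement and C3 with the arrangement opposite to the target, which step 19 inverts. The demand is a syn-selective, auxiliary-controlled aldol.

**19 to 17 (through 18).** The C3=C bond to the isopropylidene carbon is restored. The demand is ozonolysis of the electron-rich alkene of 17 only.

## Other disconnections considered

**Alternative 1:** The cut is the C6–O1 bond, leading back to the hydroperoxy epoxide A1 (C3 hydroperoxide, C6–C7 terminal epoxide). In the forward key step, mild acid would let the C3 hydroperoxide open the epoxide at the tertiary carbon C6 in a 6-exo mode with inversion, giving the hydroxymethyl dioxane A2.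

- In its favour: the closure runs under acid, so the base-sensitivity of a β-hydroxy hydroperoxide, which is the main worry of step 19 in the chosen plan, does not arise. On this point it is the better of the two.
- Also in its favour: A2 needs one oxidation to reach a C7 aldehyde, against one glycol cleavage from 30. This is equal.
- Against it here: A1 needs a configurationally defined secondary hydroperoxide at C3, next to the branched C2. Bringing it in by intermolecular substitution at a β-branched secondary sulfonate would compete with elimination. The chosen plan makes its only intermolecular C–OO bond at the tertiary carbon with excess H2O2 and closes the hindered secondary centre intramolecularly.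
- Structure and mechanism: both plans invert C6 by opening a tertiary epoxide and share the risk of partial SN1 leakage there (equal). Both give the same cis-3,6 ring.
- Step economy: about equal. The alternative says nothing about the carbocycle, so steps 1–10 and 21–24 or an equivalent would still be needed.

**Alternative 2:** The cut is the C3–O2 and C1–C2 bonds together, leading back to the hydroperoxy (Z)-alkene A3. In the forward key step, Pd(OAc)2 with p-benzoquinone under CO in methanol would effect anti peroxy-palladation of the alkene by the C6 hydroperoxide (6-exo), CO insertion and methanolysis, giving the dioxane ester A4.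

- In its favour: two bonds form in one step, and the anti addition to the (Z)-alkene gives the required anti relation of the C2 methyl and the C3 oxygen.
- Also in its favour: C1 arrives at the acid oxidation level. The endgame would then need no alcohol oxidation in the presence of the alkenes, and on this point and on step count it is better than the chosen plan.
- Against it here: a hydroperoxide, CO and divalent palladium are a redox-active mixture, and peroxide decomposition and CO oxidation would compete.
- The alkylpalladium intermediate can lose a β-hydrogen towards the C2 methyl before it inserts CO.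
- The configuration of C3 relative to C6 depends on the ring closure telling a methyl group from a silyloxymethyl group at C6. These are of similar size, so the cis-3,6 ring would be expected as a mixture with its epimer.
- The ester A4 would also have to pass the carbanion union with an acidic C2–H and a β-peroxy carbonyl.
- Comparison: the chosen plan is longer but fixes C2, C3 and C6 by an auxiliary, a reagent-controlled epoxidation and two inversions of known stereochemical course. The alternative is shorter but leans on substrate control that the structure does not clearly provide.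

**Alternative 3:** The cut is the C3–O and C6–O bonds together, leading back to the (E,E)-diene A5. In the forward key step, sensitised singlet oxygen would add across C3 and C6 in a [4+2] fashion to give the 3,6-dihydro-1,2-dioxine A6, whose ring alkene would then be reduced with diimide.

- In its favour: it is the shortest entry, and no hydroperoxide is handled (better on safety).
- Also in its favour: the suprafacial cycloaddition enforces the cis-3,6 relation by mechanism. This is at least the equal of two separate inversions.
- Both oxygenated arms arrive differentiated as TBDPS and TBS ethers.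
- Against it here: the face of the diene is chosen only by the C2 stereocentre through allylic strain, so the absolute configuration of C3 and C6 would be set with limited selectivity.
- The C6 terminus is trisubstituted and carries a methyl group on the inside of the s-cis conformer. This slows the cycloaddition and opens the ene pathway to allylic hydroperoxides at the C6 methyl, C7 and C2.
- Comparison: the mechanism is concerted and clean in principle, and the step economy is better than in the chosen plan. Control of the absolute configuration is weaker than with the reagent- and auxiliary-controlled steps 12 and 17, and the carbocycle still has to be made as in steps 1–10.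

Key step: step 7

Assumptions: enolates, carbanions and peroxide anions made by deprotonating a numbered compound are treated as that compound under base and carry no number of their own. Compounds 5–9 are racemic at C14 (7 is also a mixture at C13), which has no consequence because C14 becomes sp2 in step 6.

## Steps

**Step 1**
Reactants: 1 2,2-dimethylcyclohexan-1-one
Product: 2 2,2-dimethyl-6-methylidenecyclohexan-1-one
Conditions: (CH2O)n, PhNHMe·CF3CO2H, THF, reflux
Reagents that add atoms: formaldehyde (as paraformaldehyde), C=O
Why: Mannich-type α-methylenation; the ketone has one enolisable position (C14), so the iminium ion can be attacked only there and loss of N-methylaniline gives the exocyclic enone. The product is used at once because α-methylene ketones dimerise.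

**Step 2**
Reactants: 2 2,2-dimethyl-6-methylidenecyclohexan-1-one; 3 methyl (triphenylphosphoranylidene)acetate; 4 (tert-butyldimethylsilyloxy)acetaldehyde
Product: 6 methyl (2E)-4-(TBS-oxy)-2-[(3,3-dimethyl-2-oxocyclohexyl)methyl]but-2-enoate, via phosphonium ylide 5 (not isolated)
Conditions: 3, PhMe, rt; then 4, 90 °C
Reagents that add atoms: none
Why: Michael addition of the stabilised ylide to the unhindered exocyclic enone and proton transfer give the α-substituted ylide 5, which then undergoes a Wittig reaction with the aldehyde. α-Substituted stabilised ylides place the aldehyde residue trans to the ester, which fixes C8 trans to C11 (and cis to C19).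

**Step 3**
Reactants: 6 methyl (2E)-4-(TBS-oxy)-2-[(3,3-dimethyl-2-oxocyclohexyl)methyl]but-2-enoate
Product: 7 (2E)-4-(TBS-oxy)-2-[(2-hydroxy-3,3-dimethylcyclohexyl)methyl]but-2-en-1-ol
Conditions: i-Bu2AlH, CH2Cl2, −78 to 0 °C
Reagents that add atoms: none
Why: Hydride reduction takes the conjugated ester to the allylic alcohol by 1,2-addition without touching the alkene geometry. The ketone is reduced as well, which is accepted because both carbinols are oxidised together in step 4.

**Step 4**
Reactants: 7 (2E)-4-(TBS-oxy)-2-[(2-hydroxy-3,3-dimethylcyclohexyl)methyl]but-2-en-1-ol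
Product: 8 (2E)-4-(TBS-oxy)-2-[(3,3-dimethyl-2-oxocyclohexyl)methyl]but-2-enal
Conditions: Dess–Martin periodinane, NaHCO3, CH2Cl2, 0 °C to rt
Reagents that add atoms: none
Why: Dess–Martin oxidation converts the allylic primary and the hindered secondary alcohol under buffered conditions. The E enal is the more stable geometry, so no isomerisation is expected.

**Step 5**
Reactants: 8 (2E)-4-(TBS-oxy)-2-[(3,3-dimethyl-2-oxocyclohexyl)methyl]but-2-enal
Product: 9 6-[(2E)-4-(TBS-oxy)-2-ethenylbut-2-en-1-yl]-2,2-dimethylcyclohexan-1-one
Conditions: Ph3PCH3Br, KOt-Bu, THF, 0 °C; then 8, −78 to 0 °C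
Reagents that add atoms: methylenetriphenylphosphorane (from methyltriphenylphosphonium bromide and KOt-Bu), C=P(c1ccccc1)(c1ccccc1)c1ccccc1
Why: Wittig methylenation; the enal reacts at low temperature by 1,2-addition, whereas the ketone flanked by a quaternary and a tertiary carbon is inert to the ylide under these conditions. The 2-substituted 1,3-diene forms with C9=C10 untouched.

**Step 6**
Reactants: 9 6-[(2E)-4-(TBS-oxy)-2-ethenylbut-2-en-1-yl]-2,2-dimethylcyclohexan-1-one
Product: 10 2-[(2E)-4-(TBS-oxy)-2-ethenylbut-2-en-1-yl]-6,6-dimethylcyclohex-1-en-1-yl trifluoromethanesulfonate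
Conditions: KN(SiMe3)2, THF, −78 °C; then PhNTf2, −78 to 0 °C
Reagents that add atoms: N-phenylbis(trifluoromethanesulfonimide), O=S(=O)(N(c1ccccc1)S(=O)(=O)C(F)(F)F)C(F)(F)F
Why: Enol triflate formation; deprotonation can occur only at C14, the single α-hydrogen of the ketone, because C18 is quaternary. O-Sulfonylation of the enolate gives one tetrasubstituted enol triflate, and the racemic centre is erased.

**Step 7**
Reactants: 10 2-[(2E)-4-(TBS-oxy)-2-ethenylbut-2-en-1-yl]-6,6-dimethylcyclohex-1-en-1-yl trifluoromethanesulfonate
Product: 12 tert-butyl{[(2Z)-2-(5,5-dimethyl-3,4,5,6,7,8-hexahydronaphthalen-2(1H)-ylidene)ethyl]oxy}dimethylsilane, via B-alkyl-9-BBN adduct 11 (not isolated)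
Conditions: 9-BBN, THF, 0 °C to rt; then PdCl2(dppf) (cat.), AsPh3, Cs2CO3, DMF/THF/H2O, 50 °C
Reagents that add atoms: none
Why: 9-BBN adds to the only monosubstituted alkene through the four-centre syn transition state with boron on the terminal carbon C12; the trisubstituted C9=C10 and the electron-poor tetrasubstituted enol triflate alkene are far slower, so a single B-alkyl borane 11 should result. Oxidative addition of the C13–OTf bond to zerovalent palladium, formation of the borate by the base, transmetallation of the primary alkyl group and reductive elimination then join C12 to C13; the closest known reaction type is the intramolecular B-alkyl Suzuki–Miyaura coupling of alkylboranes with enol triflates. Ring B is closed by reductive elimination from a seven-membered palladacycle, which gives the six-membered ring with the former enol triflate alkene C13=C14 endocyclic at the ring fusion and C9=C10 exocyclic. No stereocentre is formed. The step needs chemoselective hydroboration, a fixed alkene position and an untouched C9=C10 geometry: the first follows from the substitution pattern, the second from the quaternary C18 that allowed only one enol triflate in step 6, and the third because neither the hydroboration nor the palladium cycle passes through an allyl cation or an allylpalladium species at C8–C10. The wide bite angle of dppf favours reductive elimination over β-hydride elimination, and the allylic silyl ether is not ionised by zerovalent palladium.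

**Step 8**
Reactants: 12 tert-butyl{[(2Z)-2-(5,5-dimethyl-3,4,5,6,7,8-hexahydronaphthalen-2(1H)-ylidene)ethyl]oxy}dimethylsilane
Product: 13 (2Z)-2-(5,5-dimethyl-3,4,5,6,7,8-hexahydronaphthalen-2(1H)-ylidene)ethan-1-ol
Conditions: Bu4NF, THF, 0 °C to rt
Reagents that add atoms: none
Why: Fluoride-mediated desilylation, driven by the strength of the Si–F bond; the skipped diene is not affected.

**Step 9**
Reactants: 13 (2Z)-2-(5,5-dimethyl-3,4,5,6,7,8-hexahydronaphthalen-2(1H)-ylidene)ethan-1-ol
Product: 14 (2Z)-2-(2-chloroethylidene)-5,5-dimethyl-1,2,3,4,5,6,7,8-octahydronaphthalene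
Conditions: N-chlorosuccinimide, Me2S, CH2Cl2, −20 to 0 °C
Reagents that add atoms: N-chlorosuccinimide, ClN1C(=O)CCC1=O
Why: Corey–Kim chlorination; the alkoxysulfonium salt is displaced by chloride in an SN2 reaction at the primary allylic carbon at low temperature, which avoids allylic transposition and keeps the C9=C10 geometry. The reagent is preformed so that no electrophilic chlorine meets the tetrasubstituted alkene.

**Step 10**
Reactants: 14 (2Z)-2-(2-chloroethylidene)-5,5-dimethyl-1,2,3,4,5,6,7,8-octahydronaphthalene
Product: 16 [(2Z)-2-(5,5-dimethyl-3,4,5,6,7,8-hexahydronaphthalen-2(1H)-ylidene)ethyl]diphenylphosphane oxide, via allylic diphenylphosphane 15 (not isolated)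
Conditions: KPPh2, THF, −78 °C; then aq. H2O2, CH2Cl2, 0 °C
Reagents that add atoms: potassium diphenylphosphide, [K+].[P-](c1ccccc1)c1ccccc1; hydrogen peroxide, OO
Why: SN2 displacement of the primary allylic chloride by the phosphide followed by oxidation at phosphorus is the standard entry to allylic diphenylphosphine oxides. Dilute H2O2 does not epoxidise unactivated alkenes.

**Step 11**
Reactants: 17 (2E)-3,7-dimethylocta-2,6-dien-1-yl acetate (geranyl acetate)
Product: 19 (2E)-3-methyl-6-oxohex-2-en-1-yl acetate, via secondary ozonide 18 (not isolated)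
Conditions: O3 (1 equiv), CH2Cl2, −78 °C; then PPh3, −78 °C to rt
Reagents that add atoms: ozone, [O-][O+]=O
Why: Ozonolysis; the electron-rich 6,7-alkene reacts much faster than the 2,3-alkene, which is deactivated by the allylic acetate. One equivalent at low temperature and reduction of the ozonide should deliver the aldehyde with the E alkene intact.

**Step 12**
Reactants: 20 (4S)-4-benzyl-3-propanoyl-1,3-oxazolidin-2-one; 19 (2E)-3-methyl-6-oxohex-2-en-1-yl acetate
Product: 23 (2E,6R,7S)-8-[(4S)-4-benzyl-2-oxo-1,3-oxazolidin-3-yl]-6-hydroxy-3,7-dimethyl-8-oxooct-2-en-1-yl acetate, via dibutylboron enolate 21 (not isolated), via dibutylboron aldolate 22 (not isolated)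
Conditions: Bu2BOTf, i-Pr2NEt, CH2Cl2, −78 to 0 °C; then 19, −78 to 0 °C; then pH 7 buffer, MeOH, H2O2, 0 °C
Reagents that add atoms: none
Why: Evans syn-aldol; the (Z)-boron enolate reacts through a closed Zimmerman–Traxler chair in which the benzyl group of the auxiliary shields one enolate face. This sets C2 (S here, the arrangement of the target) and C3 (R here) with methyl and hydroxyl syn. C3 is deliberately made with the arrangement opposite to the target because step 19 inverts it.

**Step 13**
Reactants: 23 (2E,6R,7S)-8-[(4S)-4-benzyl-2-oxo-1,3-oxazolidin-3-yl]-6-hydroxy-3,7-dimethyl-8-oxooct-2-en-1-yl acetate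
Product: 24 (2E,6R,7R)-6,8-dihydroxy-3,7-dimethyloct-2-en-1-yl acetate
Conditions: NaBH4, THF/H2O, 0 °C to rt
Reagents that add atoms: none
Why: Reductive removal of the auxiliary; the activated exocyclic imide carbonyl is reduced by borohydride in wet THF while a simple acetate is not, and C2 does not epimerise under these conditions.

**Step 14**
Reactants: 24 (2E,6R,7R)-6,8-dihydroxy-3,7-dimethyloct-2-en-1-yl acetate
Product: 25 (2E,6R,7R)-8-(TBDPS-oxy)-6-hydroxy-3,7-dimethyloct-2-en-1-yl acetate
Conditions: TBDPSCl, imidazole, CH2Cl2, 0 °C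
Reagents that add atoms: tert-butyl(chloro)diphenylsilane, Cl[Si](c1ccccc1)(c1ccccc1)C(C)(C)C
Why: Silylation with the bulky chlorosilane is selective for the primary hydroxyl (C1) over the secondary one (C3).

**Step 15**
Reactants: 25 (2E,6R,7R)-8-(TBDPS-oxy)-6-hydroxy-3,7-dimethyloct-2-en-1-yl acetate
Product: 26 (2E,6R,7R)-8-(TBDPS-oxy)-6-(methanesulfonyloxy)-3,7-dimethyloct-2-en-1-yl acetate
Conditions: MsCl, Et3N, CH2Cl2, 0 °C
Reagents that add atoms: methanesulfonyl chloride, CS(Cl)(=O)=O
Why: Sulfonylation at oxygen proceeds with retention and installs the leaving group for step 19. It also removes the free C3 hydroxyl before the epoxide is made, so no tetrahydrofuran can form by 5-exo epoxide opening.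

**Step 16**
Reactants: 26 (2E,6R,7R)-8-(TBDPS-oxy)-6-(methanesulfonyloxy)-3,7-dimethyloct-2-en-1-yl acetate
Product: 27 (2R,3R,6E)-1-(TBDPS-oxy)-8-hydroxy-2,6-dimethyloct-6-en-3-yl methanesulfonate
Conditions: K2CO3, MeOH, 0 °C to rt
Reagents that add atoms: none
Why: Transesterification of the acetate with carbonate in methanol is faster than substitution or elimination of the β-branched secondary mesylate at this temperature.

**Step 17**
Reactants: 27 (2R,3R,6E)-1-(TBDPS-oxy)-8-hydroxy-2,6-dimethyloct-6-en-3-yl methanesulfonate
Product: 28 (2R,3R)-1-(TBDPS-oxy)-5-[(2S,3S)-3-(hydroxymethyl)-2-methyloxiran-2-yl]-2-methylpentan-3-yl methanesulfonate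
Conditions: Ti(Oi-Pr)4, L-(+)-diethyl tartrate, t-BuOOH, 4 Å MS, CH2Cl2, −20 °C
Reagents that add atoms: tert-butyl hydroperoxide, CC(C)(C)OO
Why: Sharpless asymmetric epoxidation; the allylic alcohol binds to the titanium tartrate and oxygen is delivered to one face under reagent control (the L-(+)-tartrate gives the 2S,3S epoxy alcohol from geraniol-type substrates). C6 is thereby set with its oxygen on the face that step 18 inverts, and the remote C2 and C3 centres do not interfere.

**Step 18**
Reactants: 28 (2R,3R)-1-(TBDPS-oxy)-5-[(2S,3S)-3-(hydroxymethyl)-2-methyloxiran-2-yl]-2-methylpentan-3-yl methanesulfonate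
Product: 29 (2R,3R,6R,7S)-1-(TBDPS-oxy)-6-hydroperoxy-7,8-dihydroxy-2,6-dimethyloctan-3-yl methanesulfonate
Conditions: anhydrous H2O2 in Et2O, H3PMo12O40 (cat.), rt
Reagents that add atoms: hydrogen peroxide, OO
Why: Acid-catalysed perhydrolysis of a trisubstituted epoxide; H2O2 attacks the tertiary carbon C6, which carries most of the positive charge, from the side opposite to the epoxide oxygen (borderline SN2, inversion). This gives the tertiary hydroperoxide with the target arrangement at C6, and the C8 hydroxyl further disfavours attack at C7.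

**Step 19**
Reactants: 29 (2R,3R,6R,7S)-1-(TBDPS-oxy)-6-hydroperoxy-7,8-dihydroxy-2,6-dimethyloctan-3-yl methanesulfonate
Product: 30 (1S)-1-{(3R,6S)-6-[(2R)-1-(TBDPS-oxy)propan-2-yl]-3-methyl-1,2-dioxan-3-yl}ethane-1,2-diol
Conditions: KOt-Bu (1 equiv), 18-crown-6, THF, 0 °C to rt
Reagents that add atoms: none
Why: Intramolecular SN2 alkylation of a peroxide anion; the hydroperoxide, far more acidic than the alcohols, is deprotonated and displaces the secondary mesylate in a 6-exo-tet closure with inversion at C3. C3 thereby takes the S arrangement of the target, with the C3 side chain cis to the C7 arm, and one equivalent of base keeps the alkoxide concentration low.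

**Step 20**
Reactants: 30 (1S)-1-{(3R,6S)-6-[(2R)-1-(TBDPS-oxy)propan-2-yl]-3-methyl-1,2-dioxan-3-yl}ethane-1,2-diol
Product: 31 (3R,6S)-6-[(2R)-1-(TBDPS-oxy)propan-2-yl]-3-methyl-1,2-dioxane-3-carbaldehyde
Conditions: NaIO4, THF/H2O, rt
Reagents that add atoms: none
Why: Periodate cleavage of the 1,2-diol through the cyclic periodate ester gives the non-enolisable α-peroxy aldehyde; periodate does not attack dialkyl peroxides.

**Step 21**
Reactants: 16 [(2Z)-2-(5,5-dimethyl-3,4,5,6,7,8-hexahydronaphthalen-2(1H)-ylidene)ethyl]diphenylphosphane oxide; 31 (3R,6S)-6-[(2R)-1-(TBDPS-oxy)propan-2-yl]-3-methyl-1,2-dioxane-3-carbaldehyde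
Product: 33 tert-butyl{[(2R)-2-{(3S,6R)-6-[3-(5,5-dimethyl-3,4,5,6,7,8-hexahydronaphthalen-2(1H)-ylidene)prop-1-en-1-yl]-6-methyl-1,2-dioxan-3-yl}propyl]oxy}diphenylsilane (Z at C9=C10; E/Z mixture at C7=C8), via lithium β-oxido phosphine oxide 32 (not isolated)
Conditions: n-BuLi, THF, −78 °C; then 31, −78 °C to rt
Reagents that add atoms: none
Why: Horner–Wittig olefination; the lithiated allylic phosphine oxide adds through its α-carbon (the γ-carbon C10 is fully substituted) and the β-oxido phosphine oxide loses diphenylphosphinate on warming to give the diene. Exocyclic allylic phosphine oxide anions of this kind keep their alkene geometry at low temperature, as in the couplings used for vitamin D trienes. Addition to the non-enolisable aldehyde at −78 °C is expected to outrun attack on the O–O bond.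

**Step 22**
Reactants: 33 tert-butyl{[(2R)-2-{(3S,6R)-6-[3-(5,5-dimethyl-3,4,5,6,7,8-hexahydronaphthalen-2(1H)-ylidene)prop-1-en-1-yl]-6-methyl-1,2-dioxan-3-yl}propyl]oxy}diphenylsilane
Product: 34 tert-butyl{[(2R)-2-{(3S,6S)-6-[(3Z)-3-(5,5-dimethyl-3,4,5,6,7,8-hexahydronaphthalen-2(1H)-ylidene)propyl]-6-methyl-1,2-dioxan-3-yl}propyl]oxy}diphenylsilane
Conditions: KO2CN=NCO2K, AcOH, MeOH/CH2Cl2, 0 °C to rt, added in portions
Reagents that add atoms: none
Why: Diimide reduction; concerted syn transfer of two hydrogens does not cleave O–O bonds and discriminates by alkene substitution. The 1,2-disubstituted C7=C8 should therefore be reduced before the trisubstituted C9=C10, and the tetrasubstituted C13=C14 is inert. The reaction is stopped as soon as the diene is consumed.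

**Step 23**
Reactants: 34 tert-butyl{[(2R)-2-{(3S,6S)-6-[(3Z)-3-(5,5-dimethyl-3,4,5,6,7,8-hexahydronaphthalen-2(1H)-ylidene)propyl]-6-methyl-1,2-dioxan-3-yl}propyl]oxy}diphenylsilane
Product: 35 (2R)-2-{(3S,6S)-6-[(3Z)-3-(5,5-dimethyl-3,4,5,6,7,8-hexahydronaphthalen-2(1H)-ylidene)propyl]-6-methyl-1,2-dioxan-3-yl}propan-1-ol
Conditions: Bu4NF, AcOH, THF, rt
Reagents that add atoms: none
Why: Fluoride-mediated desilylation, buffered with acetic acid so that the medium stays too weakly basic for a Kornblum–DeLaMare loss of C3–H; dialkyl peroxides tolerate these conditions.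

**Step 24**
Reactants: 35 (2R)-2-{(3S,6S)-6-[(3Z)-3-(5,5-dimethyl-3,4,5,6,7,8-hexahydronaphthalen-2(1H)-ylidene)propyl]-6-methyl-1,2-dioxan-3-yl}propan-1-ol
Product: 37 (2S)-2-{(3S,6S)-6-[(3Z)-3-(5,5-dimethyl-3,4,5,6,7,8-hexahydronaphthalen-2(1H)-ylidene)propyl]-6-methyl-1,2-dioxan-3-yl}propanoic acid, via aldehyde 36 (not isolated)
Conditions: TEMPO (cat.), PhI(OAc)2, MeCN/H2O, rt
Reagents that add atoms: water, O
Why: Oxoammonium (TEMPO) oxidation with PhI(OAc)2 as terminal oxidant takes the primary alcohol to the aldehyde 36, whose hydrate is oxidised on to the acid in the aqueous medium. The conditions are near neutral, so C2 should not epimerise, the β-peroxy carbonyl should not eliminate, and the isolated alkenes are not attacked.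

## Compound list

1 | 2,2-dimethylcyclohexan-1-one | CC1(C)CCCCC1=O | starting material
2 | 2,2-dimethyl-6-methylidenecyclohexan-1-one | C=C1CCCC(C)(C)C1=O | intermediate
3 | methyl (triphenylphosphoranylidene)acetate | COC(=O)C=P(c1ccccc1)(c1ccccc1)c1ccccc1 | starting material
4 | (tert-butyldimethylsilyloxy)acetaldehyde | CC(C)(C)[Si](C)(C)OCC=O | starting material
5 | methyl 3-(3,3-dimethyl-2-oxocyclohexyl)-2-(triphenylphosphoranylidene)propanoate, racemic (not isolated) | COC(=O)C(CC1CCCC(C)(C)C1=O)=P(c1ccccc1)(c1ccccc1)c1ccccc1 | intermediate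
6 | methyl (2E)-4-(TBS-oxy)-2-[(3,3-dimethyl-2-oxocyclohexyl)methyl]but-2-enoate, racemic at the ring CH | COC(=O)/C(CC1CCCC(C)(C)C1=O)=C/CO[Si](C)(C)C(C)(C)C | intermediate
7 | (2E)-4-(TBS-oxy)-2-[(2-hydroxy-3,3-dimethylcyclohexyl)methyl]but-2-en-1-ol, mixture of ring diastereomers | OC/C(CC1CCCC(C)(C)C1O)=C/CO[Si](C)(C)C(C)(C)C | intermediate
8 | (2E)-4-(TBS-oxy)-2-[(3,3-dimethyl-2-oxocyclohexyl)methyl]but-2-enal, racemic | O=C/C(CC1CCCC(C)(C)C1=O)=C/CO[Si](C)(C)C(C)(C)C | intermediate
9 | 6-[(2E)-4-(TBS-oxy)-2-ethenylbut-2-en-1-yl]-2,2-dimethylcyclohexan-1-one, racemic | C=C/C(CC1CCCC(C)(C)C1=O)=C/CO[Si](C)(C)C(C)(C)C | intermediate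
10 | 2-[(2E)-4-(TBS-oxy)-2-ethenylbut-2-en-1-yl]-6,6-dimethylcyclohex-1-en-1-yl trifluoromethanesulfonate | CC(C)(C)[Si](C)(C)OC/C=C(/C=C)CC1=C(OS(=O)(=O)C(F)(F)F)C(C)(C)CCC1 | intermediate
11 | 2-[(2Z)-2-[2-(9-borabicyclo[3.3.1]nonan-9-yl)ethyl]-4-(TBS-oxy)but-2-en-1-yl]-6,6-dimethylcyclohex-1-en-1-yl trifluoromethanesulfonate (not isolated) | CC(C)(C)[Si](C)(C)OC/C=C(/CCB1C2CCCC1CCC2)CC1=C(OS(=O)(=O)C(F)(F)F)C(C)(C)CCC1 | intermediate
12 | tert-butyl{[(2Z)-2-(5,5-dimethyl-3,4,5,6,7,8-hexahydronaphthalen-2(1H)-ylidene)ethyl]oxy}dimethylsilane | CC(C)(C)[Si](C)(C)OC/C=C1/CCC2=C(CCCC2(C)C)C1 | intermediate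
13 | (2Z)-2-(5,5-dimethyl-3,4,5,6,7,8-hexahydronaphthalen-2(1H)-ylidene)ethan-1-ol | OC/C=C1/CCC2=C(CCCC2(C)C)C1 | intermediate
14 | (2Z)-2-(2-chloroethylidene)-5,5-dimethyl-1,2,3,4,5,6,7,8-octahydronaphthalene | ClC/C=C1/CCC2=C(CCCC2(C)C)C1 | intermediate
15 | [(2Z)-2-(5,5-dimethyl-3,4,5,6,7,8-hexahydronaphthalen-2(1H)-ylidene)ethyl]diphenylphosphane (not isolated) | C(/C=C1/CCC2=C(CCCC2(C)C)C1)P(c1ccccc1)c1ccccc1 | intermediate
16 | [(2Z)-2-(5,5-dimethyl-3,4,5,6,7,8-hexahydronaphthalen-2(1H)-ylidene)ethyl]diphenylphosphane oxide | O=P(C/C=C1/CCC2=C(CCCC2(C)C)C1)(c1ccccc1)c1ccccc1 | intermediate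
17 | (2E)-3,7-dimethylocta-2,6-dien-1-yl acetate (geranyl acetate) | CC(C)=CCC/C(C)=C/COC(C)=O | starting material
18 | (2E)-5-(5,5-dimethyl-1,2,4-trioxolan-3-yl)-3-methylpent-2-en-1-yl acetate, epimer mixture (not isolated) | CC1(C)OOC(CC/C(C)=C/COC(C)=O)O1 | intermediate
19 | (2E)-3-methyl-6-oxohex-2-en-1-yl acetate | O=CCC/C(C)=C/COC(C)=O | intermediate
20 | (4S)-4-benzyl-3-propanoyl-1,3-oxazolidin-2-one | CCC(=O)N1[C@@H](Cc2ccccc2)COC1=O | starting material
21 | (Z)-dibutylboron enolate of 20 (not isolated) | CCCCB(CCCC)O/C(=C\C)N1[C@@H](Cc2ccccc2)COC1=O | intermediate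
22 | dibutylboron aldolate of 23 (not isolated) | CCCCB(CCCC)O[C@H](CC/C(C)=C/COC(C)=O)[C@H](C)C(=O)N1[C@@H](Cc2ccccc2)COC1=O | intermediate
23 | (2E,6R,7S)-8-[(4S)-4-benzyl-2-oxo-1,3-oxazolidin-3-yl]-6-hydroxy-3,7-dimethyl-8-oxooct-2-en-1-yl acetate | O[C@H](CC/C(C)=C/COC(C)=O)[C@H](C)C(=O)N1[C@@H](Cc2ccccc2)COC1=O | intermediate
24 | (2E,6R,7R)-6,8-dihydroxy-3,7-dimethyloct-2-en-1-yl acetate | C[C@H](CO)[C@H](O)CC/C(C)=C/COC(C)=O | intermediate
25 | (2E,6R,7R)-8-(TBDPS-oxy)-6-hydroxy-3,7-dimethyloct-2-en-1-yl acetate | C[C@H](CO[Si](c1ccccc1)(c1ccccc1)C(C)(C)C)[C@H](O)CC/C(C)=C/COC(C)=O | intermediate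
26 | (2E,6R,7R)-8-(TBDPS-oxy)-6-(methanesulfonyloxy)-3,7-dimethyloct-2-en-1-yl acetate | C[C@H](CO[Si](c1ccccc1)(c1ccccc1)C(C)(C)C)[C@H](OS(C)(=O)=O)CC/C(C)=C/COC(C)=O | intermediate
27 | (2R,3R,6E)-1-(TBDPS-oxy)-8-hydroxy-2,6-dimethyloct-6-en-3-yl methanesulfonate | C[C@H](CO[Si](c1ccccc1)(c1ccccc1)C(C)(C)C)[C@H](OS(C)(=O)=O)CC/C(C)=C/CO | intermediate
28 | (2R,3R)-1-(TBDPS-oxy)-5-[(2S,3S)-3-(hydroxymethyl)-2-methyloxiran-2-yl]-2-methylpentan-3-yl methanesulfonate | C[C@H](CO[Si](c1ccccc1)(c1ccccc1)C(C)(C)C)[C@H](OS(C)(=O)=O)CC[C@]1(C)O[C@H]1CO | intermediate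
29 | (2R,3R,6R,7S)-1-(TBDPS-oxy)-6-hydroperoxy-7,8-dihydroxy-2,6-dimethyloctan-3-yl methanesulfonate | C[C@H](CO[Si](c1ccccc1)(c1ccccc1)C(C)(C)C)[C@H](OS(C)(=O)=O)CC[C@@](C)(OO)[C@@H](O)CO | intermediate
30 | (1S)-1-{(3R,6S)-6-[(2R)-1-(TBDPS-oxy)propan-2-yl]-3-methyl-1,2-dioxan-3-yl}ethane-1,2-diol | C[C@H](CO[Si](c1ccccc1)(c1ccccc1)C(C)(C)C)[C@@H]1CC[C@](C)([C@@H](O)CO)OO1 | intermediate
31 | (3R,6S)-6-[(2R)-1-(TBDPS-oxy)propan-2-yl]-3-methyl-1,2-dioxane-3-carbaldehyde | C[C@H](CO[Si](c1ccccc1)(c1ccccc1)C(C)(C)C)[C@@H]1CC[C@](C)(C=O)OO1 | intermediate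
32 | lithium alkoxide of the C7-hydroxy C8-diphenylphosphoryl adduct of 16 and 31, mixture at C7 and C8 (not isolated) | C[C@H](CO[Si](c1ccccc1)(c1ccccc1)C(C)(C)C)[C@@H]1CC[C@](C)(C([O-])C(/C=C2/CCC3=C(CCCC3(C)C)C2)P(=O)(c2ccccc2)c2ccccc2)OO1.[Li+] | intermediate
33 | tert-butyl{[(2R)-2-{(3S,6R)-6-[3-(5,5-dimethyl-3,4,5,6,7,8-hexahydronaphthalen-2(1H)-ylidene)prop-1-en-1-yl]-6-methyl-1,2-dioxan-3-yl}propyl]oxy}diphenylsilane, Z at C9=C10, E/Z mixture at C7=C8 | C[C@H](CO[Si](c1ccccc1)(c1ccccc1)C(C)(C)C)[C@@H]1CC[C@](C)(C=C/C=C2/CCC3=C(CCCC3(C)C)C2)OO1 | intermediate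
34 | tert-butyl{[(2R)-2-{(3S,6S)-6-[(3Z)-3-(5,5-dimethyl-3,4,5,6,7,8-hexahydronaphthalen-2(1H)-ylidene)propyl]-6-methyl-1,2-dioxan-3-yl}propyl]oxy}diphenylsilane | C[C@H](CO[Si](c1ccccc1)(c1ccccc1)C(C)(C)C)[C@@H]1CC[C@](C)(CC/C=C2/CCC3=C(CCCC3(C)C)C2)OO1 | intermediate
35 | (2R)-2-{(3S,6S)-6-[(3Z)-3-(5,5-dimethyl-3,4,5,6,7,8-hexahydronaphthalen-2(1H)-ylidene)propyl]-6-methyl-1,2-dioxan-3-yl}propan-1-ol | C[C@H](CO)[C@@H]1CC[C@](C)(CC/C=C2/CCC3=C(CCCC3(C)C)C2)OO1 | intermediate
36 | (2S)-2-{(3S,6S)-6-[(3Z)-3-(5,5-dimethyl-3,4,5,6,7,8-hexahydronaphthalen-2(1H)-ylidene)propyl]-6-methyl-1,2-dioxan-3-yl}propanal (not isolated) | C[C@H](C=O)[C@@H]1CC[C@](C)(CC/C=C2/CCC3=C(CCCC3(C)C)C2)OO1 | intermediate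
37 | (2S)-2-{(3S,6S)-6-[(3Z)-3-(5,5-dimethyl-3,4,5,6,7,8-hexahydronaphthalen-2(1H)-ylidene)propyl]-6-methyl-1,2-dioxan-3-yl}propanoic acid | C[C@H](C(=O)O)[C@@H]1CC[C@](C)(CC/C=C2/CCC3=C(CCCC3(C)C)C2)OO1 | target

## Step count and least certain steps

Total step count: 24. Longest linear sequence: 14 steps (steps 1–10 followed by 21–24; the branch 11–20 followed by 21–24 is equally long).

**Step 7 (key step).** The most likely failure is slow oxidative addition at the hindered tetrasubstituted triflate next to C18, so that hydrolysis of the triflate by the aqueous base and protodeboronation of 11 overtake the coupling. A second concern is incomplete or twofold hydroboration of the diene.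

Fallback: the closure is moved to a base-free organozinc coupling. It sets out from 10. Hydroboration as before, but with oxidation of 11 by NaBO3, would give the primary alcohol 2-[(2E)-4-(TBS-oxy)-2-(2-hydroxyethyl)but-2-en-1-yl]-6,6-dimethylcyclohex-1-en-1-yl triflate F1. I2, PPh3 and imidazole would convert it into the iodide F2. Zinc insertion (Zn, LiCl, THF) would give the alkylzinc iodide F3, which is closed on the enol triflate with Pd(PPh3)4 in an intramolecular Negishi coupling. The route is rejoined at 12.

**Step 19.** The most likely failure is loss of the hydroperoxide by base-induced Grob-type fragmentation across C6–C7, through the small equilibrium amount of C7 alkoxide. This competes with an SN2 reaction that is slow because C3 is secondary and β-branched; elimination of the mesylate is the second competitor.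

Fallback: the free hydroxyls are removed before the peroxide anion is generated. It sets out from 29. Et3SiOTf and 2,6-lutidine would give the tris(triethylsilyl) derivative F4, which carries a silyl peroxide and two silyl ethers. Bu4NF at 0 °C cleaves the weak Si–OO bond first, and the peroxide anion, with no alkoxide present, should close to the bis(triethylsilyl) dioxane F5. Acid methanolysis (pyridinium p-toluenesulfonate, MeOH) removes the triethylsilyl groups, and the route is rejoined at 30.

**Step 21.** The most likely failure is competing attack of the lithiated phosphine oxide on the O–O bond or on C3–H, because addition to the neopentyl-type aldehyde is slowed by the quaternary C6. Incomplete elimination of the lithium adduct 32 is a lesser concern.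

Fallback: a Julia–Kocienski olefination with a potassium sulfonyl carbanion generated in the presence of the aldehyde. It sets out from 13. A Mitsunobu reaction with 1-phenyl-1H-tetrazole-5-thiol would give the allylic sulfide F6, and oxidation (H2O2, (NH4)6Mo7O24, EtOH) the sulfone F7. KN(SiMe3)2 is then added to a mixture of F7 and 31 at −78 °C. The route is rejoined at 33.

**Step 22.** The most likely failure is reduction at the wrong end of the conjugated diene. C7=C8 is shielded by the quaternary C6, so its advantage over the exocyclic trisubstituted C9=C10 may be small and over-reduced material would be hard to remove.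

Fallback: the reduction is given a more reactive substrate. It sets out from 16 and 31. The Horner–Wittig addition is quenched at −78 °C with acetic acid, and the erythro β-hydroxy phosphine oxide F8 (the kinetic adduct of lithiated phosphine oxides) is isolated. Syn-elimination with KN(SiMe3)2 in THF at 0 °C would give the (7Z)-diene F9. Its cis alkene next to C6 is strained and twisted out of conjugation, so it should take up diimide faster than C9=C10. Reduction as in step 22 rejoins the route at 34.

## Further compounds

F1 | step 7 | 2-[(2E)-4-(TBS-oxy)-2-(2-hydroxyethyl)but-2-en-1-yl]-6,6-dimethylcyclohex-1-en-1-yl trifluoromethanesulfonate | CC(C)(C)[Si](C)(C)OC/C=C(/CCO)CC1=C(OS(=O)(=O)C(F)(F)F)C(C)(C)CCC1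
F2 | step 7 | 2-[(2E)-4-(TBS-oxy)-2-(2-iodoethyl)but-2-en-1-yl]-6,6-dimethylcyclohex-1-en-1-yl trifluoromethanesulfonate | CC(C)(C)[Si](C)(C)OC/C=C(/CCI)CC1=C(OS(=O)(=O)C(F)(F)F)C(C)(C)CCC1
F3 | step 7 | alkylzinc iodide of F2 (zinc on C12) | CC(C)(C)[Si](C)(C)OC/C=C(/CC[Zn]I)CC1=C(OS(=O)(=O)C(F)(F)F)C(C)(C)CCC1
F4 | step 19 | (2R,3R,6R,7S)-1-(TBDPS-oxy)-2,6-dimethyl-7,8-bis(triethylsilyloxy)-6-(triethylsilylperoxy)octan-3-yl methanesulfonate | C[C@H](CO[Si](c1ccccc1)(c1ccccc1)C(C)(C)C)[C@H](OS(C)(=O)=O)CC[C@@](C)(OO[Si](CC)(CC)CC)[C@@H](O[Si](CC)(CC)CC)CO[Si](CC)(CC)CC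
F5 | step 19 | tert-butyl{[(2R)-2-{(3S,6R)-6-[(1S)-1,2-bis(triethylsilyloxy)ethyl]-6-methyl-1,2-dioxan-3-yl}propyl]oxy}diphenylsilane | C[C@H](CO[Si](c1ccccc1)(c1ccccc1)C(C)(C)C)[C@@H]1CC[C@](C)([C@@H](O[Si](CC)(CC)CC)CO[Si](CC)(CC)CC)OO1
F6 | step 21 | 5-{[(2Z)-2-(5,5-dimethyl-3,4,5,6,7,8-hexahydronaphthalen-2(1H)-ylidene)ethyl]sulfanyl}-1-phenyl-1H-tetrazole | C(/C=C1/CCC2=C(CCCC2(C)C)C1)Sc1nnnn1-c1ccccc1
F7 | step 21 | 5-{[(2Z)-2-(5,5-dimethyl-3,4,5,6,7,8-hexahydronaphthalen-2(1H)-ylidene)ethyl]sulfonyl}-1-phenyl-1H-tetrazole | O=S(=O)(C/C=C1/CCC2=C(CCCC2(C)C)C1)c1nnnn1-c1ccccc1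
F8 | step 22 | tert-butyl{[(2R)-2-{(3S,6R)-6-[2-(diphenylphosphoryl)-1-hydroxy-3-(5,5-dimethyl-3,4,5,6,7,8-hexahydronaphthalen-2(1H)-ylidene)propyl]-6-methyl-1,2-dioxan-3-yl}propyl]oxy}diphenylsilane, erythro at C7/C8 (both erythro diastereomers), Z at C9=C10 | C[C@H](CO[Si](c1ccccc1)(c1ccccc1)C(C)(C)C)[C@@H]1CC[C@](C)(C(O)C(/C=C2/CCC3=C(CCCC3(C)C)C2)P(=O)(c2ccccc2)c2ccccc2)OO1
F9 | step 22 | (7Z)-isomer of 33: tert-butyl{[(2R)-2-{(3S,6R)-6-[(1Z)-3-(5,5-dimethyl-3,4,5,6,7,8-hexahydronaphthalen-2(1H)-ylidene)prop-1-en-1-yl]-6-methyl-1,2-dioxan-3-yl}propyl]oxy}diphenylsilane, Z at C9=C10 | C[C@H](CO[Si](c1ccccc1)(c1ccccc1)C(C)(C)C)[C@@H]1CC[C@](C)(/C=C\C=C2\CCC3=C(CCCC3(C)C)C2)OO1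
A1 | alternative 1 | tert-butyl{[(2R,3S)-3-hydroperoxy-2-methyl-5-[(2S)-2-methyloxiran-2-yl]pentyl]oxy}diphenylsilane | C[C@H](CO[Si](c1ccccc1)(c1ccccc1)C(C)(C)C)[C@@H](OO)CC[C@@]1(C)CO1
A2 | alternative 1 | {(3R,6S)-6-[(2R)-1-(TBDPS-oxy)propan-2-yl]-3-methyl-1,2-dioxan-3-yl}methanol | C[C@H](CO[Si](c1ccccc1)(c1ccccc1)C(C)(C)C)[C@@H]1CC[C@](C)(CO)OO1
A3 | alternative 2 | tert-butyl{[(2R,5Z)-2-hydroperoxy-2-methylhept-5-en-1-yl]oxy}dimethylsilane | C/C=C\CC[C@](C)(CO[Si](C)(C)C(C)(C)C)OO
A4 | alternative 2 | methyl (2S)-2-[(3S,6R)-6-(TBS-oxymethyl)-6-methyl-1,2-dioxan-3-yl]propanoate | C[C@H](C(=O)OC)[C@@H]1CC[C@](C)(CO[Si](C)(C)C(C)(C)C)OO1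
A5 | alternative 3 | (2E,4E,6S)-7-(TBDPS-oxy)-1-(TBS-oxy)-2,6-dimethylhepta-2,4-diene | C[C@H](CO[Si](c1ccccc1)(c1ccccc1)C(C)(C)C)/C=C/C=C(\C)CO[Si](C)(C)C(C)(C)C
A6 | alternative 3 | tert-butyl{[(3R,6S)-6-[(2R)-1-(TBDPS-oxy)propan-2-yl]-3-methyl-3,6-dihydro-1,2-dioxin-3-yl]methoxy}dimethylsilane | C[C@H](CO[Si](c1ccccc1)(c1ccccc1)C(C)(C)C)[C@@H]1C=C[C@](C)(CO[Si](C)(C)C(C)(C)C)OO1
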